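A direct plan would release 3,5-dimethoxybenzyne from silyl triflate A1, insert it into the carboxyl C–O bond of the silyl-protected (R)-5-hydroxy-2-ynoic acid A2 and close the resulting ortho-hydroxyaryl ynone at oxygen to the 5,7-dimethoxychromone A3. The acid chain would come from epoxide A4, resolved by hydrolytic kinetic resolution and opened with an acetylide. Its weakest steps would be:
- the one-flask aryne insertion and 6-endo closure, which would be without precedent on such an acid and would hinge on regioselective aryne capture and on 6-endo over 5-exo cyclisation;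
- the kinetic resolution, which would discard at least half of the epoxide to set a single stereocentre;
- the preparative overhead (three operations to A1, alkyne carboxylation, silyl protection and removal, final chelation-controlled demethylation), which would add length without complexity.

**New strategy.** The route disconnects C3–C4 of ring C and exploits that C4 sits on ring A between two oxygens (O1 on C8a, OH on C5) that are equivalent in a symmetrical aldehyde. The formyl carbon of 2,6-dihydroxy-4-methoxybenzaldehyde (future C4) would be joined, by rhodium-catalysed formyl C–H activation and carbene insertion, to the ylide carbon (future C3) of a keto sulfoxonium ylide that carries C2, the side chain and the free (R)-carbinol; cyclodehydration at O1–C2 in the same flask would give the target. The ylide would come from an (R)-β-lactone made by catalytic asymmetric ketene–aldehyde cycloaddition, whose ring holds C2 as activated acyl group and the carbinol oxygen in masked form. No aryne, resolution, protecting group or demethylation would remain.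

Key step: step 4

Assumption (step 1): the aluminium–triamine cyclocondensation is taken to follow, for this unbranched aldehyde, the sense in which the (S,S)-ligand from (S)-valinol gives (4S)-4-alkyl lactones, hence the (R,R)-ligand; the antipodal ligand would be used should the sense be opposite.

Step 1
Reactants: 1 methyl 6-oxohexanoate
Product: 2 methyl 5-[(2R)-4-oxooxetan-2-yl]pentanoate
Conditions: AcBr (1.9 equiv), i-Pr2NEt (1.7 equiv), MeAl[BnN(CH2CH(i-Pr)NSO2CF3)2] (10 mol %, from AlMe3 and the (R,R)-bis(triflamide) BnN[CH2CH(i-Pr)NHSO2CF3]2), CH2Cl2, −50 °C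
Reagents that add atoms: acetyl bromide, CC(=O)Br
Why: Catalytic asymmetric acyl halide–aldehyde cyclocondensation (formal [2+2] of ketene, released from AcBr by the amine, with the aldehyde bound to the chiral trivalent aluminium Lewis acid), in which the triamine ligand shields one face of the coordinated aldehyde and so sets the only stereocentre as (R), while the remote methyl ester binds the catalyst far more weakly than the aldehyde and should not interfere.

Step 2
Reactants: 2 methyl 5-[(2R)-4-oxooxetan-2-yl]pentanoate
Product: 3 methyl (6R)-9-[dimethyl(oxo)-λ6-sulfanylidene]-6-hydroxy-8-oxononanoate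
Conditions: Me3S(O)I (1.3 equiv), KOt-Bu (1.2 equiv), THF, reflux; then 2, −20 to 0 °C; aq. NH4Cl
Reagents that add atoms: trimethylsulfoxonium iodide, C[S+](C)(C)=O.[I-]
Why: Acylation of dimethylsulfoxonium methylide by lactone ring opening, in which the ylide adds to the strained lactone carbonyl far faster than to the methyl ester, the ring opens at the acyl–oxygen bond so that the C–O bond at the stereocentre is not broken, and the released alkoxide takes the proton between carbonyl and sulfur to leave the stabilised keto ylide with the free carbinol.

Step 3
Reactants: 4 2,4,6-trihydroxybenzaldehyde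
Product: 5 2,6-dihydroxy-4-methoxybenzaldehyde
Conditions: Me2SO4 (1.0 equiv), K2CO3 (1.0 equiv), acetone, 0 °C to rt
Reagents that add atoms: dimethyl sulfate, COS(=O)(=O)OC
Why: Site-selective Williamson O-methylation, in which the 4-hydroxyl, para to the formyl group and not held in a hydrogen bond to it, is the most acidic and least hindered, so that one equivalent each of base and of the hard methylating agent should alkylate O-4 and leave the two equivalent ortho hydroxyls free.

Step 4
Reactants: 3 methyl (6R)-9-[dimethyl(oxo)-λ6-sulfanylidene]-6-hydroxy-8-oxononanoate; 5 2,6-dihydroxy-4-methoxybenzaldehyde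
Product: 7 penithochromone O [methyl (6R)-6-hydroxy-7-(5-hydroxy-7-methoxy-4-oxo-4H-chromen-2-yl)heptanoate], via 1,3-diketone 6 (not isolated)
Conditions: 5 (1.3 equiv), [(C5Me5)RhCl2]2 (2.5 mol %), AgSbF6 (10 mol %), NaOAc (30 mol %), ClCH2CH2Cl, 80 °C, Ar; then AcOH (2 equiv), 60 °C
Reagents that add atoms: none
Why: The phenoxide of 5 binds the cationic (C5Me5)Rh centre (trivalent rhodium) and acetate-assisted cleavage of the formyl C–H bond gives a five-membered acyl rhodacycle; the ylide carbon of 3 then coordinates, dimethyl sulfoxide leaves to give a rhodium carbene, 1,1-migratory insertion of the acyl group joins C4 to C3, and protonolysis releases 1,3-diketone 6 and the catalyst. The closest known reaction type is the rhodium-catalysed formyl C–H functionalisation of salicylaldehydes with keto sulfoxonium ylides (or diazo carbonyl compounds), which gives 2-substituted chromones. Ring C then closes at O1–C2 by 6-exo-trig addition of an ortho phenol to the aliphatic C2 ketone and loss of water from the hemiketal, which gives the aromatic γ-pyranone. No stereocentre is formed; the carbinol carbon lies two atoms from the reacting ylide carbon, none of its bonds is broken and it is not enolisable, so the configuration from step 1 should pass through. The step needs C–C coupling to outrun O–H insertion of the carbene and closure through a phenol instead of the side-chain hydroxyl; the first is secured because the carbene forms on the acyl rhodacycle, the second because the alkyl ketone is more electrophilic than the hindered, hydrogen-bonded aryl ketone and only the phenol closure gives an aromatic ring. Regiochemistry is not at issue, since the two ortho hydroxyls of 5 are equivalent and the one not used becomes the 5-OH.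

**Compound list**

1 | methyl 6-oxohexanoate | COC(=O)CCCCC=O | starting material
2 | methyl 5-[(2R)-4-oxooxetan-2-yl]pentanoate | COC(=O)CCCC[C@@H]1CC(=O)O1 | intermediate
3 | methyl (6R)-9-[dimethyl(oxo)-λ6-sulfanylidene]-6-hydroxy-8-oxononanoate | COC(=O)CCCC[C@@H](O)CC(=O)C=S(C)(C)=O | intermediate
4 | 2,4,6-trihydroxybenzaldehyde | O=Cc1c(O)cc(O)cc1O | starting material
5 | 2,6-dihydroxy-4-methoxybenzaldehyde | COc1cc(O)c(C=O)c(O)c1 | intermediate
6 | 1,3-diketone: methyl (6R)-10-(2,6-dihydroxy-4-methoxyphenyl)-6-hydroxy-8,10-dioxodecanoate (not isolated) | COC(=O)CCCC[C@@H](O)CC(=O)CC(=O)c1c(O)cc(OC)cc1O | intermediate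
7 | penithochromone O, methyl (6R)-6-hydroxy-7-(5-hydroxy-7-methoxy-4-oxo-4H-chromen-2-yl)heptanoate | COC(=O)CCCC[C@@H](O)Cc1cc(=O)c2c(O)cc(OC)cc2o1 | target

Total step count: 4. Longest linear sequence: 3 (steps 1, 2 and 4).

Steps most likely to fail:

Step 4. The carbene could be diverted into O–H insertion, the chelating 5-hydroxy-4-oxo product could sequester the catalyst, or water could be lost from the β-hydroxy ketone at the diketone stage. The C3–C4 coupling would then be replaced by a Claisen-type C2–C3 construction. Commercial 1-(2,6-dihydroxy-4-methoxyphenyl)ethanone F1 would be converted with MOMCl/i-Pr2NEt into 1-[4-methoxy-2,6-bis(methoxymethoxy)phenyl]ethanone F2. Its lithium enolate (LiHMDS, 2.2 equiv, THF, −78 °C) would open lactone 2 at the acyl carbon to give methyl (6R)-6-hydroxy-10-[4-methoxy-2,6-bis(methoxymethoxy)phenyl]-8,10-dioxodecanoate F3. HCl in MeOH at 40 °C would remove both acetals and cyclodehydrate to 7. The fallback sets out from 2 and returns at 7.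

Step 2. The ylide could attack the alkyl carbon of the lactone or the methyl ester. The acyl group would then be offered as an acyclic imidazolide. Lactone 2 would be hydrolysed with LiOH (1.0 equiv, THF/H2O, 0 °C; acyl–oxygen cleavage, configuration retained) to (3R)-3-hydroxy-8-methoxy-8-oxooctanoic acid F4. This would be activated with 1,1'-carbonyldiimidazole (1.05 equiv, THF, 0 °C) as methyl (6R)-6-hydroxy-8-(1H-imidazol-1-yl)-8-oxooctanoate F5 and treated at −20 °C with Me2S(O)=CH2. The fallback sets out from 2 and returns at 3.

Step 3. Methylation could occur at an ortho hydroxyl or twice. The order of events would then be reversed. Aldehyde 4 would be carried unmethylated through the conditions of step 4 with 3 to give methyl (6R)-7-(5,7-dihydroxy-4-oxo-4H-chromen-2-yl)-6-hydroxyheptanoate F6, in which the 5-OH is locked in a hydrogen bond to the C4 carbonyl. MeI (1.1 equiv) and K2CO3 (1.1 equiv) in acetone at rt would then methylate only the 7-OH. The fallback sets out from 4 and returns at 7.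

**Further compounds**

F1 | step 4 | 1-(2,6-dihydroxy-4-methoxyphenyl)ethanone | COc1cc(O)c(C(C)=O)c(O)c1
F2 | step 4 | 1-[4-methoxy-2,6-bis(methoxymethoxy)phenyl]ethanone | COCOc1cc(OC)cc(OCOC)c1C(C)=O
F3 | step 4 | methyl (6R)-6-hydroxy-10-[4-methoxy-2,6-bis(methoxymethoxy)phenyl]-8,10-dioxodecanoate | COC(=O)CCCC[C@@H](O)CC(=O)CC(=O)c1c(OCOC)cc(OC)cc1OCOC
F4 | step 2 | (3R)-3-hydroxy-8-methoxy-8-oxooctanoic acid | COC(=O)CCCC[C@@H](O)CC(=O)O
F5 | step 2 | methyl (6R)-6-hydroxy-8-(1H-imidazol-1-yl)-8-oxooctanoate | COC(=O)CCCC[C@@H](O)CC(=O)n1ccnc1
F6 | step 3 | methyl (6R)-7-(5,7-dihydroxy-4-oxo-4H-chromen-2-yl)-6-hydroxyheptanoate | COC(=O)CCCC[C@@H](O)Cc1cc(=O)c2c(O)cc(O)cc2o1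
A1 | direct plan | 3,5-dimethoxy-2-(trimethylsilyl)phenyl trifluoromethanesulfonate | COc1cc(OC)c([Si](C)(C)C)c(OS(=O)(=O)C(F)(F)F)c1
A2 | direct plan | (5R)-5-[(tert-butyldimethylsilyl)oxy]-10-methoxy-10-oxodec-2-ynoic acid | COC(=O)CCCC[C@@H](O[Si](C)(C)C(C)(C)C)CC#CC(=O)O
A3 | direct plan | methyl (6R)-6-[(tert-butyldimethylsilyl)oxy]-7-(5,7-dimethoxy-4-oxo-4H-chromen-2-yl)heptanoate | COC(=O)CCCC[C@@H](O[Si](C)(C)C(C)(C)C)Cc1cc(=O)c2c(OC)cc(OC)cc2o1
A4 | direct plan | methyl 5-[(2R)-oxiran-2-yl]pentanoate | COC(=O)CCCC[C@@H]1CO1
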